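**Retrosynthetic overview**
- Labels and feature: flavone atoms are O1–C8a, with rings A (benzo), C (pyranone) and B (aryl on C2). Ring D atoms are D1–D6, with D1 on C6, OH on D2 and CO2H on D5. Ring D is a 4-hydroxybenzoic acid (D2–OH para to D5–CO2H) whose only other substituent, C6 of ring A, sits at D1 next to the hydroxyl. Methyl coumalate leaves this pattern on an oxygen-bearing alkyne D1≡D2–O: its C3–C6 become D3–D6 and its ester marks D5.
- Disconnection 1: D1–D6 and D2–D3 are cut by a retro-[4+2] with CO2 put back. This gives a 6-(ethoxyethynyl)flavone and methyl coumalate, so the crowded C6–D1 biaryl bond is made earlier as an open C6–C(sp) bond.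
- Disconnection 2: C6–C(sp) comes from Negishi coupling of 6-iodo-tri-O-methylapigenin with ethoxyacetylene. The iodide comes from apigenin by 7,4'-O-methylation, C6 iodination beside the free 5-OH, and 5-O-methylation.
- Ring order: rings A, C and B arrive intact in apigenin and ring D is the only ring built. Ester hydrolysis and cleavage of the four ethers finish the route.

Key step: step 5

Assumption: the target SMILES carries no stereodescriptor, so the C6–D1 axis is treated as configurationally undefined and no stereocentre has to be set.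

**Step 1**
Reactants: 1 apigenin
Product: 2 apigenin 7,4'-dimethyl ether (5-hydroxy-7-methoxy-2-(4-methoxyphenyl)chromen-4-one)
Conditions: MeI (2.2 equiv), K2CO3 (2.5 equiv), DMF, rt
Reagents that add atoms: iodomethane, CI
Why: Williamson O-methylation takes the acidic 7-OH and 4'-OH first, while the 5-OH, held in a hydrogen bond to the C4 carbonyl, should stay free with two equivalents of MeI at room temperature.

**Step 2**
Reactants: 2 apigenin 7,4'-dimethyl ether
Product: 3 iodophenol (5-hydroxy-6-iodo-7-methoxy-2-(4-methoxyphenyl)chromen-4-one)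
Conditions: BnMe3N·ICl2 (1.05 equiv), CaCO3, CH2Cl2–MeOH, rt
Reagents that add atoms: benzyltrimethylammonium dichloroiodate, C[N+](C)(C)Cc1ccccc1.Cl[I-]Cl
Why: Electrophilic aromatic iodination with a dichloroiodate salt goes to C6 in 5-hydroxy-7-alkoxyflavones because the free chelated phenol steers iodine to its ortho position rather than to C8, a known preference that is lost once O5 is alkylated, and CaCO3 takes up the HCl.

**Step 3**
Reactants: 3 iodophenol
Product: 4 iodide (6-iodo-5,7-dimethoxy-2-(4-methoxyphenyl)chromen-4-one)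
Conditions: MeI (4 equiv), K2CO3, DMF, 45 °C, closed flask
Reagents that add atoms: iodomethane, CI
Why: Williamson O-methylation with excess MeI in warm DMF overcomes the hydrogen bond of the 5-OH and removes the phenol that would otherwise quench the organozinc reagent and add to the ynol ether.

**Step 4**
Reactants: 4 iodide; 5 ethoxyacetylene
Product: 8 ynol ether 6-(ethoxyethynyl)-5,7-dimethoxy-2-(4-methoxyphenyl)chromen-4-one, via lithium ethoxyacetylide 6 (not isolated), via ethoxyethynylzinc chloride 7 (not isolated)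
Conditions: 5 (2 equiv), n-BuLi, THF, −78 °C; ZnCl2, −78 → 0 °C; then 4, Pd(PPh3)4 (5 mol %), THF, rt → 45 °C; aq NaHCO3 work-up, Et3N-deactivated silica
Reagents that add atoms: none
Why: Negishi coupling of alkoxyethynylzinc halides with aryl iodides under zerovalent palladium catalysis is known, the rod-shaped nucleophile can reach the iodide between the two methoxy groups, the organozinc leaves the chromenone carbonyl alone, and the basic work-up protects the acid-sensitive ynol ether.

**Step 5**
Reactants: 8 ynol ether; 9 methyl coumalate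
Product: 11 methyl 3-[5,7-dimethoxy-2-(4-methoxyphenyl)-4-oxochromen-6-yl]-4-ethoxybenzoate, via bridged bicyclic lactone 10 (not isolated)
Conditions: 9 (3 equiv, freshly sublimed), toluene (about 1 M), 85 °C, sealed tube, Ar
Reagents that add atoms: none
Why: Inverse-electron-demand Diels–Alder addition of the electron-rich alkyne 8 to the electron-poor 2-pyranone 9, followed by retro-[4+2] loss of CO2, is the known path from methyl coumalate and donor dienophiles (ynol ethers, ynamines, ketene acetals, enol ethers) to benzoates. The ethoxy oxygen pushes electron density onto the flavone-bearing carbon D1, which bonds in advance to C6 of 9 (β to the ester, δ to the lactone carbonyl, next to the ring oxygen), while the oxygen-bearing carbon D2 closes onto C3. Ring D is therefore closed by an intermolecular, concerted but asynchronous [4+2] cycloaddition that forms D1–D6 and D2–D3 in the 2-oxabicyclo[2.2.2]octadienone 10, and extrusion of the O–C(=O) bridge from 10 delivers the arene without any oxidant. No stereocentre is carried forward, since both bridgehead centres of 10 become sp2 carbons when CO2 leaves. The selectivity required is regiochemical (D2–OEt para and D1 meta to the ester) and is secured by this donor–acceptor pairing, the same orientation in which ketene acetals give 4-alkoxybenzoates, while the rod shape of the alkyne holds the reacting carbons clear of the C5 and C7 methoxy groups. The bath stays at 85 °C because ethyl ynol ethers fragment to ethylene and a ketene by a retro-ene path above roughly 100–120 °C, and acid-free 9 in excess at high concentration is used to favour the bimolecular step and to avoid hydration of 8.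

**Step 6**
Reactants: 11 methyl ester
Product: 12 acid (3-[5,7-dimethoxy-2-(4-methoxyphenyl)-4-oxochromen-6-yl]-4-ethoxybenzoic acid)
Conditions: LiOH·H2O (5 equiv), THF–MeOH–H2O, 40 °C; then 1 M HCl to pH 2–3
Reagents that add atoms: lithium hydroxide, [Li+].[OH-]
Why: Saponification (BAc2 ester hydrolysis) cleaves the unhindered D5 methyl ester under mild base, and if hydroxide opens ring C reversibly at C2, only O1 can close again on acidification because O5 is still methylated, so ring D stays on C6.

**Step 7**
Reactants: 12 acid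
Product: 13 target (3-[5,7-dihydroxy-2-(4-hydroxyphenyl)-4-oxochromen-6-yl]-4-hydroxybenzoic acid, CNP0203666.0)
Conditions: BBr3 (12 equiv), CH2Cl2, −78 °C → rt, then 40 °C; ice–water quench
Reagents that add atoms: none
Why: Lewis-acid ether cleavage with BBr3 takes the 5-OMe first through chelation to the C4 carbonyl and the 7-OMe, 4'-OMe and D2-OEt at room temperature to 40 °C with a large excess of reagent, which is gentler than hot HI or HBr and so should avoid a Wessely–Moser opening and reclosure of ring C that would carry ring D to C8, while the water quench avoids re-esterification.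

**Compound list**
1 | apigenin | O=c1cc(-c2ccc(O)cc2)oc2cc(O)cc(O)c12 | starting material
2 | 5-hydroxy-7-methoxy-2-(4-methoxyphenyl)chromen-4-one | O=c1cc(-c2ccc(OC)cc2)oc2cc(OC)cc(O)c12 | intermediate
3 | 5-hydroxy-6-iodo-7-methoxy-2-(4-methoxyphenyl)chromen-4-one | O=c1cc(-c2ccc(OC)cc2)oc2cc(OC)c(I)c(O)c12 | intermediate
4 | 6-iodo-5,7-dimethoxy-2-(4-methoxyphenyl)chromen-4-one | O=c1cc(-c2ccc(OC)cc2)oc2cc(OC)c(I)c(OC)c12 | intermediate
5 | ethoxyacetylene | C#COCC | starting material
6 | lithium ethoxyacetylide (not isolated) | [Li]C#COCC | intermediate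
7 | ethoxyethynylzinc chloride (not isolated) | Cl[Zn]C#COCC | intermediate
8 | 6-(ethoxyethynyl)-5,7-dimethoxy-2-(4-methoxyphenyl)chromen-4-one | CCOC#Cc1c(OC)cc2oc(-c3ccc(OC)cc3)cc(=O)c2c1OC | intermediate
9 | methyl coumalate (methyl 2-oxo-2H-pyran-5-carboxylate) | COC(=O)c1ccc(=O)oc1 | starting material
10 | methyl 8-ethoxy-7-[5,7-dimethoxy-2-(4-methoxyphenyl)-4-oxochromen-6-yl]-3-oxo-2-oxabicyclo[2.2.2]octa-5,7-diene-6-carboxylate (racemic, bridgeheads tied to each other by the bicycle, not isolated) | O=C1OC2C(C(=O)OC)=CC1C(OCC)=C2c1c(OC)cc2oc(-c3ccc(OC)cc3)cc(=O)c2c1OC | intermediate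
11 | methyl 3-[5,7-dimethoxy-2-(4-methoxyphenyl)-4-oxochromen-6-yl]-4-ethoxybenzoate | CCOc1ccc(C(=O)OC)cc1-c1c(OC)cc2oc(-c3ccc(OC)cc3)cc(=O)c2c1OC | intermediate
12 | 3-[5,7-dimethoxy-2-(4-methoxyphenyl)-4-oxochromen-6-yl]-4-ethoxybenzoic acid | CCOc1ccc(C(=O)O)cc1-c1c(OC)cc2oc(-c3ccc(OC)cc3)cc(=O)c2c1OC | intermediate
13 | 3-[5,7-dihydroxy-2-(4-hydroxyphenyl)-4-oxochromen-6-yl]-4-hydroxybenzoic acid | O=C(O)c1ccc(O)c(-c2c(O)cc3oc(-c4ccc(O)cc4)cc(=O)c3c2O)c1 | target

Total step count: 7. Longest linear sequence: 7 steps (1 → 13).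

**Steps most likely to fail**

1. **Step 5.**
 - What may go wrong: the cycloaddition may be too slow at a temperature the ynol ether tolerates. Retro-ene loss of ethylene, hydration or oligomerisation of the alkyne would then outrun ring formation.
 - Fallback (sets out from 4, returns at 11): ring D is brought in ready-made by a Suzuki–Miyaura coupling.
 - Commercial methyl 3-bromo-4-hydroxybenzoate is O-ethylated (EtI, K2CO3, DMF) to methyl 3-bromo-4-ethoxybenzoate F1.
 - Miyaura borylation (B2pin2, PdCl2(dppf), KOAc, dioxane, 90 °C) gives methyl 4-ethoxy-3-(4,4,5,5-tetramethyl-1,3,2-dioxaborolan-2-yl)benzoate F2.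
 - This boronate is coupled with iodide 4 (Pd(OAc)2, SPhos, K3PO4, toluene–H2O, 100 °C), conditions made for biaryls with three ortho substituents, to give 11.

2. **Step 4.**
 - What may go wrong: slow oxidative addition at the iodide flanked by two methoxy groups may let homocoupling of the alkynylzinc and reduction of the C–I bond compete. Zinc salts or silica may also hydrate the triple bond during isolation.
 - Fallback (sets out from 4, returns at 8): the two carbons are attached as a robust enol ether and the triple bond is made last, under base.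
 - Suzuki–Miyaura coupling of 4 with commercial (E)-2-ethoxyvinylboronic acid pinacol ester (Pd(OAc)2, SPhos, K3PO4, dioxane–H2O, 80 °C) gives 6-[(E)-2-ethoxyvinyl]-5,7-dimethoxy-2-(4-methoxyphenyl)chromen-4-one F3.
 - Br2 (1.0 equiv, CH2Cl2, −78 °C) adds to the enol ether to give the 6-(1,2-dibromo-2-ethoxyethyl)flavone F4. This is not isolated but treated with Et3N to give the 6-(1-bromo-2-ethoxyvinyl)flavone F5.
 - KOtBu (THF, −78 → 0 °C) removes the second HBr, the classical dehydrobromination route to alkynyl ethers, and gives 8.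

3. **Step 7.**
 - What may go wrong: slow cleavage of the 7- and 4'-methyl ethers may force long exposure to warm BBr3 and HBr. Boron chelates may then precipitate before cleavage is complete, or ring C may open and reclose with migration of ring D.
 - Fallback (sets out from 1, returns at 13): the flavone oxygens are carried as benzyl ethers, which BBr3 removes at −78 °C. Only the ring D ethyl ether then needs 0 °C to room temperature.
 - BnBr (2.2 equiv), K2CO3, DMF turns 1 into 7,4'-di-O-benzylapigenin F6.
 - BnMe3N·ICl2 and CaCO3 give 6-iodo-7,4'-di-O-benzylapigenin F7.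
 - BnBr, K2CO3, DMF, 70 °C give 6-iodo-5,7,4'-tri-O-benzylapigenin F8.
 - Negishi coupling with 7 as in step 4 gives the tribenzyl ynol ether F9.
 - Heating with 9 as in step 5 gives, through the tribenzyl bridged lactone F10, the tribenzyl ethoxybenzoate F11.
 - LiOH gives the tribenzyl ethoxybenzoic acid F12.
 - BBr3 (8 equiv) with pentamethylbenzene as benzyl-cation trap (CH2Cl2, −78 °C → rt, water quench) then gives 13.

**Further compounds**
F1 | step 5 | methyl 3-bromo-4-ethoxybenzoate | CCOc1ccc(C(=O)OC)cc1Br
F2 | step 5 | methyl 4-ethoxy-3-(4,4,5,5-tetramethyl-1,3,2-dioxaborolan-2-yl)benzoate | CCOc1ccc(C(=O)OC)cc1B1OC(C)(C)C(C)(C)O1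
F3 | step 4 | 6-[(E)-2-ethoxyvinyl]-5,7-dimethoxy-2-(4-methoxyphenyl)chromen-4-one | CCO/C=C/c1c(OC)cc2oc(-c3ccc(OC)cc3)cc(=O)c2c1OC
F4 | step 4 | 6-(1,2-dibromo-2-ethoxyethyl)-5,7-dimethoxy-2-(4-methoxyphenyl)chromen-4-one (racemic mixture of diastereomers, not isolated) | CCOC(Br)C(Br)c1c(OC)cc2oc(-c3ccc(OC)cc3)cc(=O)c2c1OC
F5 | step 4 | 6-(1-bromo-2-ethoxyvinyl)-5,7-dimethoxy-2-(4-methoxyphenyl)chromen-4-one (E/Z mixture) | CCOC=C(Br)c1c(OC)cc2oc(-c3ccc(OC)cc3)cc(=O)c2c1OC
F6 | step 7 | 7-(benzyloxy)-2-[4-(benzyloxy)phenyl]-5-hydroxychromen-4-one | O=c1cc(-c2ccc(OCc3ccccc3)cc2)oc2cc(OCc3ccccc3)cc(O)c12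
F7 | step 7 | 7-(benzyloxy)-2-[4-(benzyloxy)phenyl]-5-hydroxy-6-iodochromen-4-one | O=c1cc(-c2ccc(OCc3ccccc3)cc2)oc2cc(OCc3ccccc3)c(I)c(O)c12
F8 | step 7 | 5,7-bis(benzyloxy)-2-[4-(benzyloxy)phenyl]-6-iodochromen-4-one | O=c1cc(-c2ccc(OCc3ccccc3)cc2)oc2cc(OCc3ccccc3)c(I)c(OCc3ccccc3)c12
F9 | step 7 | 5,7-bis(benzyloxy)-2-[4-(benzyloxy)phenyl]-6-(ethoxyethynyl)chromen-4-one | CCOC#Cc1c(OCc2ccccc2)cc2oc(-c3ccc(OCc4ccccc4)cc3)cc(=O)c2c1OCc1ccccc1
F10 | step 7 | methyl 7-{5,7-bis(benzyloxy)-2-[4-(benzyloxy)phenyl]-4-oxochromen-6-yl}-8-ethoxy-3-oxo-2-oxabicyclo[2.2.2]octa-5,7-diene-6-carboxylate (racemic, not isolated) | O=C1OC2C(C(=O)OC)=CC1C(OCC)=C2c1c(OCc2ccccc2)cc2oc(-c3ccc(OCc4ccccc4)cc3)cc(=O)c2c1OCc1ccccc1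
F11 | step 7 | methyl 3-{5,7-bis(benzyloxy)-2-[4-(benzyloxy)phenyl]-4-oxochromen-6-yl}-4-ethoxybenzoate | CCOc1ccc(C(=O)OC)cc1-c1c(OCc2ccccc2)cc2oc(-c3ccc(OCc4ccccc4)cc3)cc(=O)c2c1OCc1ccccc1
F12 | step 7 | 3-{5,7-bis(benzyloxy)-2-[4-(benzyloxy)phenyl]-4-oxochromen-6-yl}-4-ethoxybenzoic acid | CCOc1ccc(C(=O)O)cc1-c1c(OCc2ccccc2)cc2oc(-c3ccc(OCc4ccccc4)cc3)cc(=O)c2c1OCc1ccccc1
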